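The target, a trans-α,β-dibenzyl-γ-butyrolactone, carries one ArCH2 group on each of the ring carbons C3 and C4 of its oxolan-2-one ring, on opposite faces. Both exocyclic bonds, C4–CH2(trimethoxyphenyl) and C3–CH2(guaiacyl), are cut back to the C3=C4 double bond of a butenolide. In one pot, a lithiated aryl dithiane (a masked benzyl anion) adds to C4 and the resulting enolate is benzylated at C3. This makes two C–C bonds and both stereocentres without closing a ring. The acceptor is (5R)-5-(l-menthyloxy)furan-2(5H)-one; its acetal carbon C5 steers both additions and is afterwards reduced to the lactone OCH2.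

Key step: step 5

Assumption: 4-(benzyloxy)-3-methoxybenzyl alcohol (9) is taken as a catalogue chemical; the target is read as the (3R,4R)-trans lactone, which the (5R)-acetal derived from (−)-menthol should deliver.

Step 1
Reactants: 1 furfural
Product: 3 5-hydroxyfuran-2(5H)-one, via furfural endoperoxide 2 (not isolated)
Conditions: O2, rose bengal (cat.), MeOH, hν (visible), rt
Reagents that add atoms: dioxygen, O=O
Why: Dye-sensitised photo-oxygenation, in which singlet oxygen adds across C2/C5 of the furan ([4+2]) and methanolysis of the formyl-bearing endoperoxide expels methyl formate, should leave the racemic, stereolabile hydroxybutenolide.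

Step 2
Reactants: 3 5-hydroxyfuran-2(5H)-one; 4 (−)-menthol
Product: 6 (5R)-5-(l-menthyloxy)furan-2(5H)-one, via (5S)-epimer 5 (not isolated)
Conditions: CSA (cat.), toluene, Dean–Stark, reflux; crystallise from petroleum ether, −20 °C; mother liquor re-equilibrated with TsOH (cat.) and crystallised again
Reagents that add atoms: none
Why: Acid-catalysed acetalisation of the lactol OH by menthol with azeotropic removal of water should give both C5 epimers, which interconvert under acid through the acyloxycarbenium ion, so that selective crystallisation of the (5R)-diastereomer and re-equilibration of the (5S)-rich liquors (crystallisation-induced diastereomer transformation) sets C5 under control of the (1R,2S,5R)-menthyl group.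

Step 3
Reactants: 7 3,4,5-trimethoxybenzaldehyde
Product: 8 2-(3,4,5-trimethoxyphenyl)-1,3-dithiane
Conditions: HS(CH2)3SH, BF3·OEt2 (cat.), CH2Cl2, 0 °C → rt
Reagents that add atoms: propane-1,3-dithiol, SCCCS
Why: Lewis-acid-catalysed dithioacetalisation of an aromatic aldehyde (the first stage of Corey–Seebach umpolung) is reliable, and the aryl methyl ethers are inert to catalytic BF3 at this temperature.

Step 4
Reactants: 9 4-(benzyloxy)-3-methoxybenzyl alcohol
Product: 10 4-(benzyloxy)-3-methoxybenzyl bromide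
Conditions: PBr3, Et2O, 0 °C; used fresh
Reagents that add atoms: phosphorus tribromide, BrP(Br)Br
Why: Bromination of an electron-rich benzylic alcohol with PBr3 proceeds through the phosphite ester and bromide displacement, and the benzyl aryl ether is not affected.

Step 5
Reactants: 8 2-(3,4,5-trimethoxyphenyl)-1,3-dithiane; 6 (5R)-5-(l-menthyloxy)furan-2(5H)-one; 10 4-(benzyloxy)-3-methoxybenzyl bromide
Product: 13 (3R,4R,5R)-3-[4-(benzyloxy)-3-methoxybenzyl]-5-(l-menthyloxy)-4-[2-(3,4,5-trimethoxyphenyl)-1,3-dithian-2-yl]dihydrofuran-2(3H)-one, via 2-lithiodithiane 11 (not isolated), via lithium enolate 12 (not isolated)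
Conditions: 8, n-BuLi, THF, −78 → −20 °C; 6, THF, −78 °C; 10, TMEDA, −78 °C → rt; aq NH4Cl
Reagents that add atoms: none
Why: n-BuLi removes the benzylic, doubly sulfur-stabilised C2–H of 8 to give carbanion 11, which undergoes Michael addition to C4 of butenolide 6, and the lithium enolate 12 is then C-benzylated at C3 by bromide 10 (SN2) in the same flask. The closest known reaction type is the tandem conjugate addition–enolate alkylation of 5-alkoxy-2(5H)-furanones with lithiated 2-aryl-1,3-dithianes (Corey–Seebach nucleophiles). No ring is closed, so no mode of closure applies. C4 is set by the C5 menthyloxy group, which blocks its own face of the flat butenolide so that the bulky nucleophile enters anti (4,5-trans). C3 is set by the new quaternary dithianyl group at C4, which sends the electrophile to the opposite face of the enolate (3,4-trans), while C5 is not touched. The step needs 1,4- over 1,2-addition, secured by the soft, delocalised, hindered anion and the ester-type carbonyl, and C-mono-alkylation, secured by the reactive benzylic bromide, TMEDA de-aggregation of the enolate and the hindered tertiary C3–H of 13.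

Step 6
Reactants: 13 (3R,4R,5R)-3-[4-(benzyloxy)-3-methoxybenzyl]-5-(l-menthyloxy)-4-[2-(3,4,5-trimethoxyphenyl)-1,3-dithian-2-yl]dihydrofuran-2(3H)-one
Product: 14 (3R,4R,5R)-3-[4-(benzyloxy)-3-methoxybenzyl]-5-(l-menthyloxy)-4-(3,4,5-trimethoxybenzyl)dihydrofuran-2(3H)-one
Conditions: Raney Ni (W-2, washed neutral, excess), EtOH–THF, rt → 50 °C
Reagents that add atoms: none
Why: Raney nickel hydrogenolysis of the two benzylic C–S bonds (Mozingo-type desulfurisation) should turn the dithiane carbon into the benzylic CH2 of the trimethoxybenzyl arm, with C3, C4 and C5 uninvolved and the lactone acetal and aryl benzyl ether tolerated by neutral catalyst at moderate temperature without added hydrogen.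

Step 7
Reactants: 14 (3R,4R,5R)-3-[4-(benzyloxy)-3-methoxybenzyl]-5-(l-menthyloxy)-4-(3,4,5-trimethoxybenzyl)dihydrofuran-2(3H)-one
Product: 17 (3R,4R)-3-[4-(benzyloxy)-3-methoxybenzyl]-4-(3,4,5-trimethoxybenzyl)dihydrofuran-2(3H)-one, via oxo carboxylate 15 (not isolated), via hydroxy carboxylate 16 (not isolated)
Conditions: NaBH4, KOH, EtOH–H2O, rt; then 2 M HCl to pH 2, rt
Reagents that add atoms: potassium hydroxide, [K+].[OH-] (its oxygen enters the carboxyl group of 15 and 16; one carboxyl oxygen leaves again as water on lactonisation)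
Why: Saponification–reduction–lactonisation, in which hydroxide opens the pseudo-ester to a carboxylate whose menthyl hemiacetal collapses to aldehyde 15 with loss of menthol, borohydride reduces the aldehyde at once to 16 and acid closes the γ-hydroxy acid to the γ-lactone, so that the former acetal carbon becomes C5H2 while C3 is shielded from enolisation as the carboxylate and C4 stays intact provided reduction outruns enolisation of 15.

Step 8
Reactants: 17 (3R,4R)-3-[4-(benzyloxy)-3-methoxybenzyl]-4-(3,4,5-trimethoxybenzyl)dihydrofuran-2(3H)-one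
Product: 18 (3R,4R)-3-(4-hydroxy-3-methoxybenzyl)-4-(3,4,5-trimethoxybenzyl)dihydrofuran-2(3H)-one
Conditions: H2 (1 atm), 10% Pd/C, EtOAc–EtOH, rt
Reagents that add atoms: none
Why: Catalytic hydrogenolysis of the aryl benzyl ether under neutral conditions should free the phenol without touching the lactone, the aryl methyl ethers or the two stereocentres.

Compound list (l-menthyl = (1R,2S,5R)-2-isopropyl-5-methylcyclohexyl)

1 | furfural (furan-2-carbaldehyde) | O=Cc1ccco1 | starting material
2 | furfural endoperoxide (2,3,7-trioxabicyclo[2.2.1]hept-5-ene-1-carbaldehyde, racemic, transient) | O=CC12OOC(C=C1)O2 | intermediate (not isolated)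
3 | 5-hydroxyfuran-2(5H)-one (racemic lactol, C5 stereolabile) | O=C1OC(O)C=C1 | intermediate
4 | (−)-menthol, (1R,2S,5R)-2-isopropyl-5-methylcyclohexan-1-ol | CC(C)[C@@H]1CC[C@@H](C)C[C@H]1O | starting material
5 | (5S)-epimer, (5S)-5-(l-menthyloxy)furan-2(5H)-one | O=C1O[C@H](O[C@@H]2C[C@H](C)CC[C@H]2C(C)C)C=C1 | intermediate (not isolated)
6 | (5R)-5-(l-menthyloxy)furan-2(5H)-one | O=C1O[C@@H](O[C@@H]2C[C@H](C)CC[C@H]2C(C)C)C=C1 | intermediate
7 | 3,4,5-trimethoxybenzaldehyde | COc1cc(C=O)cc(OC)c1OC | starting material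
8 | 2-(3,4,5-trimethoxyphenyl)-1,3-dithiane | COc1cc(C2SCCCS2)cc(OC)c1OC | intermediate
9 | 4-(benzyloxy)-3-methoxybenzyl alcohol | COc1cc(CO)ccc1OCc1ccccc1 | starting material
10 | 4-(benzyloxy)-3-methoxybenzyl bromide | COc1cc(CBr)ccc1OCc1ccccc1 | intermediate
11 | 2-lithiodithiane, 2-lithio-2-(3,4,5-trimethoxyphenyl)-1,3-dithiane | [Li]C1(SCCCS1)c1cc(OC)c(OC)c(OC)c1 | intermediate (not isolated)
12 | lithium enolate, lithium (4R,5R)-5-(l-menthyloxy)-4-[2-(3,4,5-trimethoxyphenyl)-1,3-dithian-2-yl]-4,5-dihydrofuran-2-olate (dithianyl trans to the menthyloxy group) | [Li]OC1=C[C@@H](C3(SCCCS3)c4cc(OC)c(OC)c(OC)c4)[C@H](O[C@@H]2C[C@H](C)CC[C@H]2C(C)C)O1 | intermediate (not isolated)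
13 | (3R,4R,5R)-3-[4-(benzyloxy)-3-methoxybenzyl]-5-(l-menthyloxy)-4-[2-(3,4,5-trimethoxyphenyl)-1,3-dithian-2-yl]dihydrofuran-2(3H)-one (3,4-trans, 4,5-trans) | COc1cc(C[C@H]2C(=O)O[C@@H](O[C@@H]3C[C@H](C)CC[C@H]3C(C)C)[C@@H]2C2(SCCCS2)c2cc(OC)c(OC)c(OC)c2)ccc1OCc1ccccc1 | intermediate
14 | (3R,4R,5R)-3-[4-(benzyloxy)-3-methoxybenzyl]-5-(l-menthyloxy)-4-(3,4,5-trimethoxybenzyl)dihydrofuran-2(3H)-one | COc1cc(C[C@H]2C(=O)O[C@@H](O[C@@H]3C[C@H](C)CC[C@H]3C(C)C)[C@@H]2Cc2cc(OC)c(OC)c(OC)c2)ccc1OCc1ccccc1 | intermediate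
15 | oxo carboxylate, potassium (2R,3R)-2-[4-(benzyloxy)-3-methoxybenzyl]-4-oxo-3-(3,4,5-trimethoxybenzyl)butanoate | COc1cc(C[C@@H](C(=O)[O-])[C@H](C=O)Cc2cc(OC)c(OC)c(OC)c2)ccc1OCc1ccccc1.[K+] | intermediate (not isolated)
16 | hydroxy carboxylate, potassium (2R,3R)-2-[4-(benzyloxy)-3-methoxybenzyl]-4-hydroxy-3-(3,4,5-trimethoxybenzyl)butanoate | COc1cc(C[C@@H](C(=O)[O-])[C@H](CO)Cc2cc(OC)c(OC)c(OC)c2)ccc1OCc1ccccc1.[K+] | intermediate (not isolated)
17 | (3R,4R)-3-[4-(benzyloxy)-3-methoxybenzyl]-4-(3,4,5-trimethoxybenzyl)dihydrofuran-2(3H)-one | COc1cc(C[C@H]2C(=O)OC[C@@H]2Cc2cc(OC)c(OC)c(OC)c2)ccc1OCc1ccccc1 | intermediate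
18 | (3R,4R)-3-(4-hydroxy-3-methoxybenzyl)-4-(3,4,5-trimethoxybenzyl)dihydrofuran-2(3H)-one | COc1cc(C[C@H]2C(=O)OC[C@@H]2Cc2cc(OC)c(OC)c(OC)c2)ccc1O | target

Total step count: 8
Longest linear sequence: 6 steps (steps 1, 2, 5, 6, 7, 8, from furfural)

Steps most likely to fail

Step 5. The enolate 12 may be protonated or may alkylate sluggishly next to the bulky dithianyl group, and the trans selectivity at C3 may erode. The fallback separates the two bond formations and moves the alkylation behind the desulfurisation. It sets out from 6 and 8.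
- Anion 11 is added to 6 at −78 °C and the enolate is quenched with aqueous NH4Cl to give (4R,5R)-5-(l-menthyloxy)-4-[2-(3,4,5-trimethoxyphenyl)-1,3-dithian-2-yl]dihydrofuran-2(3H)-one F1.
- Raney nickel in EtOH should convert this into (4R,5R)-5-(l-menthyloxy)-4-(3,4,5-trimethoxybenzyl)dihydrofuran-2(3H)-one F2.
- LDA in THF at −78 °C should form lithium (4R,5R)-5-(l-menthyloxy)-4-(3,4,5-trimethoxybenzyl)-4,5-dihydrofuran-2-olate F3 (not isolated). Its alkylation with 10, anti to the C4 benzyl group, should give 14, where the route is rejoined; step 6 is then not needed.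

Step 6. Hydrogenolysis of the hindered quaternary C–S bonds beside the menthyl acetal may stall, or the benzyl ether may be lost on nickel. The fallback reverses the order of events: the auxiliary is removed first and the smaller lactone is desulfurised with a different reductant. It sets out from 13.
- NaBH4/KOH in EtOH–H2O should lead through potassium (2R,3R)-2-[4-(benzyloxy)-3-methoxybenzyl]-4-oxo-3-[2-(3,4,5-trimethoxyphenyl)-1,3-dithian-2-yl]butanoate F4 (not isolated) and potassium (2R,3R)-2-[4-(benzyloxy)-3-methoxybenzyl]-4-hydroxy-3-[2-(3,4,5-trimethoxyphenyl)-1,3-dithian-2-yl]butanoate F5 (not isolated).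
- Acidification with HCl should give (3R,4R)-3-[4-(benzyloxy)-3-methoxybenzyl]-4-[2-(3,4,5-trimethoxyphenyl)-1,3-dithian-2-yl]dihydrofuran-2(3H)-one F6.
- Nickel boride (NiCl2·6H2O, NaBH4, MeOH–THF, 0 °C) should then give 17, where the route is rejoined, bypassing 14.

Step 7. C4 may epimerise through the enolisable aldehyde 15 in hydroxide, or the pseudo-ester may open incompletely. The fallback cleaves the acetal under acid and reduces at near-neutral pH. It sets out from 14.
- Aqueous TFA in THF should hydrolyse the menthyl acetal to the lactol (3R,4R)-3-[4-(benzyloxy)-3-methoxybenzyl]-5-hydroxy-4-(3,4,5-trimethoxybenzyl)dihydrofuran-2(3H)-one F7 (C5 epimers, in equilibrium with the open aldehyde acid).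
- KHCO3 and KBH4 in EtOH–H2O at 0 °C should take it through 15 and 16 without free hydroxide.
- Dilute HCl should close the lactone to 17, where the route is rejoined.

Further compounds
F1 | step 5 | (4R,5R)-5-(l-menthyloxy)-4-[2-(3,4,5-trimethoxyphenyl)-1,3-dithian-2-yl]dihydrofuran-2(3H)-one | O=C1C[C@@H](C3(SCCCS3)c4cc(OC)c(OC)c(OC)c4)[C@H](O[C@@H]2C[C@H](C)CC[C@H]2C(C)C)O1
F2 | step 5 | (4R,5R)-5-(l-menthyloxy)-4-(3,4,5-trimethoxybenzyl)dihydrofuran-2(3H)-one | O=C1C[C@@H](Cc3cc(OC)c(OC)c(OC)c3)[C@H](O[C@@H]2C[C@H](C)CC[C@H]2C(C)C)O1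
F3 | step 5 | lithium (4R,5R)-5-(l-menthyloxy)-4-(3,4,5-trimethoxybenzyl)-4,5-dihydrofuran-2-olate | [Li]OC1=C[C@@H](Cc3cc(OC)c(OC)c(OC)c3)[C@H](O[C@@H]2C[C@H](C)CC[C@H]2C(C)C)O1
F4 | step 6 | potassium (2R,3R)-2-[4-(benzyloxy)-3-methoxybenzyl]-4-oxo-3-[2-(3,4,5-trimethoxyphenyl)-1,3-dithian-2-yl]butanoate | COc1cc(C[C@@H](C(=O)[O-])[C@H](C=O)C2(SCCCS2)c2cc(OC)c(OC)c(OC)c2)ccc1OCc1ccccc1.[K+]
F5 | step 6 | potassium (2R,3R)-2-[4-(benzyloxy)-3-methoxybenzyl]-4-hydroxy-3-[2-(3,4,5-trimethoxyphenyl)-1,3-dithian-2-yl]butanoate | COc1cc(C[C@@H](C(=O)[O-])[C@H](CO)C2(SCCCS2)c2cc(OC)c(OC)c(OC)c2)ccc1OCc1ccccc1.[K+]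
F6 | step 6 | (3R,4R)-3-[4-(benzyloxy)-3-methoxybenzyl]-4-[2-(3,4,5-trimethoxyphenyl)-1,3-dithian-2-yl]dihydrofuran-2(3H)-one | COc1cc(C[C@H]2C(=O)OC[C@@H]2C2(SCCCS2)c2cc(OC)c(OC)c(OC)c2)ccc1OCc1ccccc1
F7 | step 7 | (3R,4R)-3-[4-(benzyloxy)-3-methoxybenzyl]-5-hydroxy-4-(3,4,5-trimethoxybenzyl)dihydrofuran-2(3H)-one (C5 epimers) | COc1cc(C[C@H]2C(=O)OC(O)[C@@H]2Cc2cc(OC)c(OC)c(OC)c2)ccc1OCc1ccccc1
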